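**Plan**

- Retrosynthesis: with the two silyl ethers and the 4'-acetate removed last, the C4–C4a aryl ketone bond is cut to an (S)-3-aryloxy-3-arylpropanoic acid. The O1–C2 ether bond is then cut to a phenol and an (R)-β-hydroxy ester, and the C8–C1'' bond to phloroglucinol and geranyl bromide.
- Forward: ring A is phloroglucinol, C-geranylated and bis-silylated. Ring B comes from 4'-hydroxyacetophenone, homologated to an allyl β-keto ester and reduced. The halves are joined through O1–C2, and ring C (the pyranone) is closed last by acylation of ring A.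
- Enabling feature: on ring A the geranyl group occupies C8, so C4a is the only free carbon ortho to O1, and it is ortho to O1 and O5 and para to O7.
- Stereochemistry: C2 is set as the (R)-carbinol by catalyst-controlled asymmetric transfer hydrogenation, inverted to (S) in the Mitsunobu etherification, and then carried only through neutral or weakly acidic steps. The 2''E olefin comes with geranyl bromide.

Key step: step 8

Remark: geranyl = (2E)-3,7-dimethylocta-2,6-dien-1-yl and TBS = tert-butyldimethylsilyl; the (R,R)-TsDPEN ruthenium catalyst is assumed to give the (R)-carbinol, as it does with aryl methyl ketones.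

**Step 1**
Reactants: 1 phloroglucinol; 2 geranyl bromide
Product: 3 2-geranylbenzene-1,3,5-triol
Conditions: 1 (3 equiv), DBU (1 equiv), THF, 0 °C to rt
Reagents that add atoms: none
Why: Phenolate C-allylation of the ambident phloroglucinol monoanion is favoured with a soft allylic bromide in a weakly polar medium, the three ring carbons are equivalent so only one mono-C-geranyl product can form, and the excess of triol holds back dialkylation.

**Step 2**
Reactants: 3 2-geranylbenzene-1,3,5-triol
Product: 4 3,5-bis(tert-butyldimethylsilyloxy)-2-geranylphenol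
Conditions: TBSCl (2.0 equiv), imidazole, DMF, −20 to 0 °C
Reagents that add atoms: tert-butyldimethylsilyl chloride, CC(C)(C)[Si](C)(C)Cl
Why: Silyl ether formation should take the unhindered hydroxyl para to the geranyl group first and then either of the two equivalent ortho hydroxyls, so the main bis-silyl ether keeps one free OH next to the chain; the outcome is statistically limited, and mono- and tris-silylated material is separated and recycled.

**Step 3**
Reactants: 5 4'-hydroxyacetophenone
Product: 6 allyl 3-(4-hydroxyphenyl)-3-oxopropanoate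
Conditions: NaH (3.5 equiv), diallyl carbonate (2.5 equiv), THF, reflux; then 1 M HCl, 0 °C
Reagents that add atoms: diallyl carbonate, C=CCOC(=O)OCC=C
Why: Crossed Claisen condensation of the ketone enolate with a dialkyl carbonate is driven by deprotonation of the β-keto ester formed, while the phenol is held as its unreactive sodium phenoxide.

**Step 4**
Reactants: 6 allyl 3-(4-hydroxyphenyl)-3-oxopropanoate
Product: 7 allyl 3-(4-acetoxyphenyl)-3-oxopropanoate
Conditions: Ac2O (1.1 equiv), pyridine, CH2Cl2, 0 °C
Reagents that add atoms: acetic anhydride, CC(=O)OC(C)=O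
Why: Pyridine-mediated O-acetylation picks the phenol, the most acidic and most nucleophilic hydroxyl, whereas the β-keto ester enol is not acetylated at 0 °C without an acyl-transfer catalyst.

**Step 5**
Reactants: 7 allyl 3-(4-acetoxyphenyl)-3-oxopropanoate
Product: 8 allyl (3R)-3-(4-acetoxyphenyl)-3-hydroxypropanoate
Conditions: RuCl[(R,R)-TsDPEN](p-cymene) (1 mol%), HCO2H–Et3N (5:2), EtOAc, rt
Reagents that add atoms: none
Why: Noyori asymmetric transfer hydrogenation delivers hydride to one face of the aryl ketone through its CH–π-organised six-membered transition state, the (R,R)-ligand setting the (R)-carbinol, and unlike hydrogenation with H2 it leaves the allyl ester olefin and the aryl acetate untouched.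

**Step 6**
Reactants: 4 3,5-bis(tert-butyldimethylsilyloxy)-2-geranylphenol; 8 allyl (3R)-3-(4-acetoxyphenyl)-3-hydroxypropanoate
Product: 9 allyl (3S)-3-(4-acetoxyphenyl)-3-[3,5-bis(tert-butyldimethylsilyloxy)-2-geranylphenoxy]propanoate
Conditions: PPh3, DIAD (added last, slowly), toluene, 0 °C to rt
Reagents that add atoms: none
Why: In this Mitsunobu etherification the phenol protonates the betaine and its phenoxide displaces the benzylic oxyphosphonium by SN2 with inversion, turning the (R)-alcohol into the (S)-aryl ether, while the 4-acetoxy group disfavours ionisation and the non-polar solvent at low temperature limits dehydration to the cinnamate.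

**Step 7**
Reactants: 9 allyl (3S)-3-(4-acetoxyphenyl)-3-[3,5-bis(tert-butyldimethylsilyloxy)-2-geranylphenoxy]propanoate
Product: 10 (3S)-3-(4-acetoxyphenyl)-3-[3,5-bis(tert-butyldimethylsilyloxy)-2-geranylphenoxy]propanoic acid
Conditions: Pd(PPh3)4 (3 mol%), N-methylaniline (2 equiv), THF, rt; cold aq. citric acid work-up
Reagents that add atoms: none
Why: In this Tsuji–Trost deallylation Pd(0) ionises the allyl ester and the weakly basic, poorly acylating N-methylaniline traps the π-allyl unit, so the acid is released without hydroxide and the aryl acetate, the silyl ethers and the β-aryloxy stereocentre are left alone.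

**Step 8**
Reactants: 10 (3S)-3-(4-acetoxyphenyl)-3-[3,5-bis(tert-butyldimethylsilyloxy)-2-geranylphenoxy]propanoic acid
Product: 12 (2S)-4'-acetoxy-5,7-bis(tert-butyldimethylsilyloxy)-8-geranylflavanone, via mixed trifluoroacetic anhydride 11 (not isolated)
Conditions: TFAA (1.3 equiv), 2,6-di-tert-butyl-4-methylpyridine (2.5 equiv), CH2Cl2, −20 to 0 °C
Reagents that add atoms: trifluoroacetic anhydride, O=C(OC(=O)C(F)(F)F)C(F)(F)F (its trifluoroacetyl group is carried only by intermediate 11)
Why: The acid and trifluoroacetic anhydride give the mixed anhydride 11, whose acyl carbon is attacked by C4a of the same aryl ether ring in an electrophilic aromatic substitution, and loss of trifluoroacetate and then of the ring proton gives the aryl ketone. The closest known reaction is the intramolecular Friedel–Crafts acylation of 3-aryloxypropanoic acids of phloroglucinol ethers to chroman-4-ones under trifluoroacetic anhydride activation. The pyranone ring closes as a six-membered ring by 6-exo-trig attack of the arene on the acyl carbon, forming C4–C4a. No stereocentre is created; C2 is carried through, protected by the hindered non-nucleophilic pyridine buffer, the low temperature and the 4'-acetate, which disfavours ionisation of the benzylic C2–O1 bond. The step needs acylation at C4a only, and the substrate secures it: C8 is blocked by geranyl, the other free ring carbon (C6) cannot be reached by the three-atom tether, and C4a is activated by O1 and O5 (ortho) and O7 (para). Selectivity over the geranyl olefins and over β-elimination of the aryloxide rests on the absence of free strong acid and of any strong base.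

**Step 9**
Reactants: 12 (2S)-4'-acetoxy-5,7-bis(tert-butyldimethylsilyloxy)-8-geranylflavanone
Product: 13 (2S)-4'-acetoxy-5,7-dihydroxy-8-geranylflavanone
Conditions: HF·pyridine, pyridine, THF, 0 °C to rt
Reagents that add atoms: none
Why: Fluoride-mediated cleavage of the two aryl silyl ethers with pyridine-buffered HF is mild enough to spare the aryl acetate, the geranyl olefins and the C2 stereocentre, which a basic fluoride source could scramble through chalcone formation.

**Step 10**
Reactants: 13 (2S)-4'-acetoxy-5,7-dihydroxy-8-geranylflavanone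
Product: 14 sophoraflavanone A, (2S)-5,7,4'-trihydroxy-8-geranylflavanone
Conditions: NH4OAc (excess), MeOH–H2O (4:1), rt
Reagents that add atoms: none
Why: Ammonium acetate-promoted methanolysis (transesterification) cleaves aryl acetates selectively under neutral conditions, and near pH 7 the flavanone should not open to the chalcone, so C2 stays (S).

**Compound list**

1 | phloroglucinol (benzene-1,3,5-triol) | Oc1cc(O)cc(O)c1 | starting material
2 | geranyl bromide, (2E)-1-bromo-3,7-dimethylocta-2,6-diene | CC(C)=CCC/C(C)=C/CBr | starting material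
3 | 2-geranylbenzene-1,3,5-triol | CC(C)=CCC/C(C)=C/Cc1c(O)cc(O)cc1O | intermediate
4 | 3,5-bis(tert-butyldimethylsilyloxy)-2-geranylphenol (free OH ortho to the geranyl group) | CC(C)=CCC/C(C)=C/Cc1c(O)cc(O[Si](C)(C)C(C)(C)C)cc1O[Si](C)(C)C(C)(C)C | intermediate
5 | 4'-hydroxyacetophenone | CC(=O)c1ccc(O)cc1 | starting material
6 | allyl 3-(4-hydroxyphenyl)-3-oxopropanoate | C=CCOC(=O)CC(=O)c1ccc(O)cc1 | intermediate
7 | allyl 3-(4-acetoxyphenyl)-3-oxopropanoate | C=CCOC(=O)CC(=O)c1ccc(OC(C)=O)cc1 | intermediate
8 | allyl (3R)-3-(4-acetoxyphenyl)-3-hydroxypropanoate | C=CCOC(=O)C[C@@H](O)c1ccc(OC(C)=O)cc1 | intermediate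
9 | allyl (3S)-3-(4-acetoxyphenyl)-3-[3,5-bis(tert-butyldimethylsilyloxy)-2-geranylphenoxy]propanoate | CC(C)=CCC/C(C)=C/Cc1c(O[Si](C)(C)C(C)(C)C)cc(O[Si](C)(C)C(C)(C)C)cc1O[C@H](c1ccc(OC(C)=O)cc1)CC(=O)OCC=C | intermediate
10 | (3S)-3-(4-acetoxyphenyl)-3-[3,5-bis(tert-butyldimethylsilyloxy)-2-geranylphenoxy]propanoic acid | CC(C)=CCC/C(C)=C/Cc1c(O[Si](C)(C)C(C)(C)C)cc(O[Si](C)(C)C(C)(C)C)cc1O[C@H](c1ccc(OC(C)=O)cc1)CC(=O)O | intermediate
11 | mixed anhydride of acid 10 with trifluoroacetic acid (not isolated) | CC(C)=CCC/C(C)=C/Cc1c(O[Si](C)(C)C(C)(C)C)cc(O[Si](C)(C)C(C)(C)C)cc1O[C@H](c1ccc(OC(C)=O)cc1)CC(=O)OC(=O)C(F)(F)F | intermediate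
12 | (2S)-4'-acetoxy-5,7-bis(tert-butyldimethylsilyloxy)-8-geranylflavanone | CC(C)=CCC/C(C)=C/Cc1c(O[Si](C)(C)C(C)(C)C)cc(O[Si](C)(C)C(C)(C)C)c2c1O[C@H](c1ccc(OC(C)=O)cc1)CC2=O | intermediate
13 | (2S)-4'-acetoxy-5,7-dihydroxy-8-geranylflavanone | CC(C)=CCC/C(C)=C/Cc1c(O)cc(O)c2c1O[C@H](c1ccc(OC(C)=O)cc1)CC2=O | intermediate
14 | sophoraflavanone A, (2S)-5,7,4'-trihydroxy-8-geranylflavanone | CC(C)=CCC/C(C)=C/Cc1c(O)cc(O)c2c1O[C@H](c1ccc(O)cc1)CC2=O | target

**Step count and risks**

Total step count: 10. Longest linear sequence: 8 steps (5 to 14 through steps 3–10); the phloroglucinol branch (steps 1 and 2) joins at step 6.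

Steps most likely to fail:

1. Step 8 (ring closure). The activated acid may lose the aryloxide by β-elimination, or the acid set free may protonate the geranyl olefins and the benzylic ether, before C4a is acylated. The fallback sets out from acid 10 and comes back at flavanone 12. Activation is separated from ring closure, and the Brønsted-acid manifold is replaced by a Lewis-acid one. 1-Chloro-N,N,2-trimethylpropenylamine in CH2Cl2 at 0 °C should convert 10 under neutral conditions into (3S)-3-(4-acetoxyphenyl)-3-[3,5-bis(tert-butyldimethylsilyloxy)-2-geranylphenoxy]propanoyl chloride F1. This is closed with SnCl4 and 2,6-di-tert-butyl-4-methylpyridine in CH2Cl2 at −78 °C, a classical Friedel–Crafts acylation run at a temperature where elimination and olefin protonation should be slow.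

2. Step 6 (Mitsunobu etherification). Dehydration of the activated β-hydroxy ester to the cinnamate through its acidic α-hydrogens, or partial ionisation at the benzylic carbon with erosion of enantiopurity, may compete with SN2 by the ortho-substituted phenol. The fallback sets out from hydroxy ester 8 (with phenol 4) and comes back at acid 10. The ether is made at the alcohol oxidation level, where no carbonyl acidifies the neighbouring CH2.
   - Pd(PPh3)4 and N-methylaniline should free (3R)-3-(4-acetoxyphenyl)-3-hydroxypropanoic acid F2.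
   - BH3·THF at 0 °C reduces the carboxylic acid selectively to 4-[(1R)-1,3-dihydroxypropyl]phenyl acetate F3.
   - Et3SiCl and imidazole at −78 °C silylate the primary hydroxyl to give 4-[(1R)-1-hydroxy-3-(triethylsilyloxy)propyl]phenyl acetate F4.
   - Mitsunobu coupling with 4 (PPh3, DIAD, toluene) proceeds with inversion to 4-[(1S)-1-[3,5-bis(tert-butyldimethylsilyloxy)-2-geranylphenoxy]-3-(triethylsilyloxy)propyl]phenyl acetate F5.
   - PPTS in methanol at 0 °C removes only the alkyl triethylsilyl ether to give 4-[(1S)-1-[3,5-bis(tert-butyldimethylsilyloxy)-2-geranylphenoxy]-3-hydroxypropyl]phenyl acetate F6.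
   - TEMPO with PhI(OAc)2 in MeCN–pH 7 buffer oxidises F6 to 10.

3. Step 1 (C-geranylation). O-Alkylation and repeated C-alkylation of the ambident triphenol may leave little of the mono-C-geranyl product. The fallback sets out from phloroglucinol 1 and geranyl bromide 2 and comes back at triol 3. Directed ortho-metalation replaces phenolate alkylation. MOMCl and iPr2NEt in CH2Cl2 give 1,3,5-tris(methoxymethoxy)benzene F7. n-BuLi and TMEDA in THF at 0 °C lithiate the carbon between two acetal oxygens, and catalytic CuI with 2 gives 2-geranyl-1,3,5-tris(methoxymethoxy)benzene F8. Dilute HCl in methanol at room temperature then removes the three acetals to give 3.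

**Further compounds**

F1 | step 8 | (3S)-3-(4-acetoxyphenyl)-3-[3,5-bis(tert-butyldimethylsilyloxy)-2-geranylphenoxy]propanoyl chloride | CC(C)=CCC/C(C)=C/Cc1c(O[Si](C)(C)C(C)(C)C)cc(O[Si](C)(C)C(C)(C)C)cc1O[C@H](c1ccc(OC(C)=O)cc1)CC(=O)Cl
F2 | step 6 | (3R)-3-(4-acetoxyphenyl)-3-hydroxypropanoic acid | OC(=O)C[C@@H](O)c1ccc(OC(C)=O)cc1
F3 | step 6 | 4-[(1R)-1,3-dihydroxypropyl]phenyl acetate | OCC[C@@H](O)c1ccc(OC(C)=O)cc1
F4 | step 6 | 4-[(1R)-1-hydroxy-3-(triethylsilyloxy)propyl]phenyl acetate | CC[Si](CC)(CC)OCC[C@@H](O)c1ccc(OC(C)=O)cc1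
F5 | step 6 | 4-[(1S)-1-[3,5-bis(tert-butyldimethylsilyloxy)-2-geranylphenoxy]-3-(triethylsilyloxy)propyl]phenyl acetate | CC(C)=CCC/C(C)=C/Cc1c(O[Si](C)(C)C(C)(C)C)cc(O[Si](C)(C)C(C)(C)C)cc1O[C@H](c1ccc(OC(C)=O)cc1)CCO[Si](CC)(CC)CC
F6 | step 6 | 4-[(1S)-1-[3,5-bis(tert-butyldimethylsilyloxy)-2-geranylphenoxy]-3-hydroxypropyl]phenyl acetate | CC(C)=CCC/C(C)=C/Cc1c(O[Si](C)(C)C(C)(C)C)cc(O[Si](C)(C)C(C)(C)C)cc1O[C@H](c1ccc(OC(C)=O)cc1)CCO
F7 | step 1 | 1,3,5-tris(methoxymethoxy)benzene | COCOc1cc(OCOC)cc(OCOC)c1
F8 | step 1 | 2-geranyl-1,3,5-tris(methoxymethoxy)benzene | CC(C)=CCC/C(C)=C/Cc1c(OCOC)cc(OCOC)cc1OCOC
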